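A direct plan would keep the furan intact from the start: 2-(5-bromopentyl)furan A1 would take up the acetate arm by radical C–H alkylation to give the bromo ester A2, and A2 would be joined by B-alkyl Suzuki coupling to the chiral vinyl acetal A3, which would come from a copper-catalysed enantioselective SN2′ alkylation of the Z-allyl chloride A4. Its weakest steps would be the asymmetric allyl–alkyl substitution, which would have to control regio- and enantioselectivity at a carbon with three similar alkyl arms; the C–H alkylation of the furan, which would rest on innate α-selectivity and could over-alkylate; and the alkyl–alkyl Suzuki coupling, in which β-hydride elimination would compete.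

The route reads the furan-2-ylacetate as the carbonylative cycloisomer of an open-chain alk-4-yn-1-one: furan O1 and C5 are the ketone, C4 and C3 its two methylenes, C2 and the exocyclic CH2 the terminal alkyne, and CO2Me comes from CO and methanol. One palladium-catalysed operation closes the ring, adds the ester and, on acidic work-up, frees the C11 aldehyde. Because no furan exists earlier, the undecyl chain can be joined at C6–C7 by anodic Kolbe cross-coupling, and C8 is taken from the mirror plane of 4-butylcyclohexanone (five ring carbons become C7–C11, the sixth leaves as CO2) by desymmetrising Baeyer–Villiger oxidation. Asymmetric allylic substitution, furan C–H alkylation and alkyl–alkyl Suzuki coupling thus have no counterpart.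

Key step: step 7

Assumption: the sense of induction of the chiral catalyst in step 1 is not predicted here; the ligand enantiomer that delivers the (S)-lactone is taken.

Step 1
Reactants: 1 4-butylcyclohexanone
Product: 2 (5S)-5-butyloxepan-2-one
Conditions: Sc(OTf)3 (5 mol%), chiral N,N′-dioxide ligand (bis-amide bis-N-oxide from a cyclic α-amino acid, 5 mol%), m-CPBA (1.2 equiv), EtOAc, −20 °C
Reagents that add atoms: m-chloroperoxybenzoic acid, O=C(OO)c1cccc(Cl)c1
Why: Catalytic enantioselective Baeyer–Villiger oxidation: the future stereocentre (C4 of 1, C8 of the target) lies on the mirror plane of the ketone, and the chiral trivalent scandium complex that holds the Criegee adduct decides which of the two enantiotopic α-methylene groups migrates to oxygen, so the configuration should be set by catalyst control, leaving the future C11 at the acid level and the carbon that is later lost as CO2 at the alcohol level.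

Step 2
Reactants: 2 (5S)-5-butyloxepan-2-one
Product: 4 (3S)-3-butyl-6,6-dimethoxyhexan-1-ol, via lactol 3 (not isolated)
Conditions: i-Bu2AlH (1.05 equiv), CH2Cl2, −78 °C; aq. KNaC4H4O6 (potassium sodium tartrate); then HC(OMe)3 (3 equiv), PPTS (5 mol%), MeOH, rt
Reagents that add atoms: trimethyl orthoformate, COC(OC)OC; methanol, CO
Why: Lactone half-reduction at −78 °C should stop at the aluminium hemiacetal, and after work-up the seven-membered lactol, which opens readily to the hydroxy aldehyde, is trapped by acid-catalysed acetalisation with the orthoformate as the open-chain dimethyl acetal without touching the stereocentre.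

Step 3
Reactants: 4 (3S)-3-butyl-6,6-dimethoxyhexan-1-ol
Product: 5 (3S)-3-butyl-6,6-dimethoxyhexanoic acid
Conditions: TEMPO (10 mol%), NaClO2 (2 equiv), NaOCl (5 mol%), MeCN/phosphate buffer pH 6.7, 35 °C; acidify to pH 4 (citric acid) at 0 °C and extract at once
Reagents that add atoms: sodium chlorite, [Na+].[O-]Cl=O
Why: TEMPO-catalysed chlorite oxidation (oxoammonium oxidation to the aldehyde, then Pinnick-type oxidation) near neutral pH should take the primary alcohol to the acid while the dimethyl acetal survives, and the stereocentre, β to the new carbonyl, cannot epimerise.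

Step 4
Reactants: 6 methyl 8-chloro-8-oxooctanoate; 7 (4-bromobut-1-yn-1-yl)trimethylsilane
Product: 9 methyl 8-oxo-12-(trimethylsilyl)dodec-11-ynoate, via Grignard reagent 8 (not isolated)
Conditions: 7, Mg, THF, rt; then added to 6 (1.1 equiv), Fe(acac)3 (3 mol%), THF, −78 °C
Reagents that add atoms: none
Why: Iron-catalysed acylation of a Grignard reagent by an acid chloride should be much faster at −78 °C than addition to the methyl ester or to the ketone formed, and the silyl group masks the acidic alkyne C–H during Grignard formation.

Step 5
Reactants: 9 methyl 8-oxo-12-(trimethylsilyl)dodec-11-ynoate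
Product: 10 8-oxododec-11-ynoic acid
Conditions: LiOH·H2O (3 equiv), THF/MeOH/H2O 2:1:1, rt; then 1 M HCl to pH 3
Reagents that add atoms: lithium hydroxide, [Li+].[OH-]
Why: Hydroxide saponifies the methyl ester and in the same pot cleaves the alkynyl C–Si bond (protodesilylation), which gives the keto acid with the free terminal alkyne.

Step 6
Reactants: 5 (3S)-3-butyl-6,6-dimethoxyhexanoic acid; 10 8-oxododec-11-ynoic acid
Product: 11 (13R)-13-butyl-16,16-dimethoxyhexadec-1-yn-5-one
Conditions: 5 (1 equiv), 10 (4 equiv), NaOMe (ca. 5% neutralisation), MeOH, Pt anode, Pt cathode, undivided cell, ca. 250 mA cm−2, 30–40 °C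
Reagents that add atoms: none
Why: Mixed Kolbe electrolysis: both carboxylates should be oxidised at platinum to primary alkyl radicals that couple at the electrode surface, the fourfold excess of the achiral acid 10 steers the statistics towards the cross product, the stereocentre sits next to the radical carbon but is never itself a radical centre and so keeps its configuration (the descriptor changes from S to R only because the CIP priorities change), and the dimethyl acetal is degenerate in methanol.

Step 7
Reactants: 11 (13R)-13-butyl-16,16-dimethoxyhexadec-1-yn-5-one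
Product: 14 methyl 2-{5-[(8R)-8-butyl-11-oxoundecyl]furan-2-yl}acetate, via cyclic ketal 12 (not isolated), via furan acetal 13 (not isolated)
Conditions: PdI2 (2 mol%), KI (20 mol%), CO/air 9:1 (40 atm), MeOH, 65 °C; vent, TsOH·H2O (5 mol%), rt; concentrate, TsOH·H2O (0.2 equiv), THF/H2O 5:1, rt
Reagents that add atoms: carbon monoxide, [C-]#[O+]; methanol, CO; water, O
Why: In methanol the C5 ketone of 11 equilibrates with its hemiketal, whose hydroxyl adds anti to the triple bond held by PdI2 in a 5-exo-dig closure that forms the O1–C2 bond of the future furan and an (E)-vinylpalladium species; CO insertion and methanolysis then give the ester and zerovalent palladium, which oxygen and the HI set free return to divalent palladium. The closest known reaction type is the PdI2/KI-catalysed oxidative cyclisation–alkoxycarbonylation of alk-4-yn-1-ones and alk-4-yn-1-ols. Acid ionises the cyclic ketal 12, and loss of methanol followed by a proton shift from C3 to the exocyclic carbon aromatises it to the furan-2-ylacetate 13, whose dimethyl acetal the same acid hydrolyses with water to the C11 aldehyde. No stereocentre is formed, C8 is separated by seven methylenes from the ring and by two from the acetal carbon and carries no acidic hydrogen, so it is not touched, and the E geometry of the exocyclic alkene disappears on aromatisation. The step needs cyclisation with a single carbonylation to win over dicarbonylation of the alkyne and over plain cycloisomerisation: the 1,4-spacing of carbonyl and alkyne makes the five-membered closure fast, the iodide-rich medium under CO pressure favours CO insertion over protonolysis of the vinylpalladium bond, and the dimethyl acetal is inert because methanol is the solvent.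

Compound list
1 | 4-butylcyclohexanone | CCCCC1CCC(=O)CC1 | starting material
2 | (5S)-5-butyloxepan-2-one | CCCC[C@@H]1CCOC(=O)CC1 | intermediate
3 | (5S)-5-butyloxepan-2-ol (lactol, in equilibrium with (4S)-4-(2-hydroxyethyl)octanal) | CCCC[C@@H]1CCOC(O)CC1 | intermediate
4 | (3S)-3-butyl-6,6-dimethoxyhexan-1-ol | CCCC[C@@H](CCC(OC)OC)CCO | intermediate
5 | (3S)-3-butyl-6,6-dimethoxyhexanoic acid | CCCC[C@@H](CCC(OC)OC)CC(=O)O | intermediate
6 | methyl 8-chloro-8-oxooctanoate | COC(=O)CCCCCCC(Cl)=O | starting material
7 | (4-bromobut-1-yn-1-yl)trimethylsilane | C[Si](C)(C)C#CCCBr | starting material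
8 | [4-(trimethylsilyl)but-3-yn-1-yl]magnesium bromide | C[Si](C)(C)C#CCC[Mg]Br | intermediate
9 | methyl 8-oxo-12-(trimethylsilyl)dodec-11-ynoate | COC(=O)CCCCCCC(=O)CCC#C[Si](C)(C)C | intermediate
10 | 8-oxododec-11-ynoic acid | OC(=O)CCCCCCC(=O)CCC#C | intermediate
11 | (13R)-13-butyl-16,16-dimethoxyhexadec-1-yn-5-one | CCCC[C@@H](CCC(OC)OC)CCCCCCCC(=O)CCC#C | intermediate
12 | methyl (2E)-2-{5-[(8R)-8-butyl-11,11-dimethoxyundecyl]-5-methoxyoxolan-2-ylidene}acetate (both C5 epimers) | CCCC[C@@H](CCC(OC)OC)CCCCCCCC1(OC)CC/C(=C\C(=O)OC)O1 | intermediate
13 | methyl 2-{5-[(8R)-8-butyl-11,11-dimethoxyundecyl]furan-2-yl}acetate | CCCC[C@@H](CCC(OC)OC)CCCCCCCc1ccc(CC(=O)OC)o1 | intermediate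
14 | methyl 2-{5-[(8R)-8-butyl-11-oxoundecyl]furan-2-yl}acetate | CCCC[C@@H](CCC=O)CCCCCCCc1ccc(CC(=O)OC)o1 | target

Total step count: 7. Longest linear sequence: 5 steps (1, 2, 3, 6, 7).

Steps most likely to fail

Step 6. Radical–radical coupling may favour the symmetrical dimers, and the primary radical from 5 may abstract the acetal hydrogen by a 1,5-shift before it couples. The fallback sets out from 4 and returns at 11, and joins the chain by olefination instead. Swern oxidation of 4 would give (3S)-3-butyl-6,6-dimethoxyhexanal F1. Wittig reaction of this aldehyde with the ylide from (5-carboxypentyl)triphenylphosphonium bromide (NaN(SiMe3)2, THF) would give (6Z,9S)-9-butyl-12,12-dimethoxydodec-6-enoic acid F2. Hydrogenation (H2, Pd/C, EtOAc) would give (9R)-9-butyl-12,12-dimethoxydodecanoic acid F3. Carbonyldiimidazole and MeNHOMe·HCl would give the Weinreb amide (9R)-9-butyl-N,12,12-trimethoxy-N-methyldodecanamide F4. Addition of Grignard reagent 8 would give (13R)-13-butyl-16,16-dimethoxy-1-(trimethylsilyl)hexadec-1-yn-5-one F5, and K2CO3 in MeOH would remove the silyl group to give 11.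

Step 7. The vinylpalladium intermediate may be protonated before CO insertion (plain cycloisomerisation to a 2-methylfuran), the alkyne may be dicarbonylated to a maleate, and the furan aldehyde may degrade during the acidic work-up. The fallback sets out from 11 and returns at 13 and then 14, and closes the ring by cyclodehydration instead. Oxidative methoxycarbonylation of the alkyne C–H (PdCl2 cat., CuCl2, NaOAc, CO 1 atm, MeOH, rt) would give methyl (14R)-14-butyl-17,17-dimethoxy-6-oxoheptadec-2-ynoate F6. Conjugate addition of pyrrolidine would give the enamino ester methyl (2E,14R)-14-butyl-17,17-dimethoxy-6-oxo-3-(pyrrolidin-1-yl)heptadec-2-enoate F7, and its hydrolysis on wet silica would give methyl (14R)-14-butyl-17,17-dimethoxy-3,6-dioxoheptadecanoate F8. Paal–Knorr cyclodehydration (TsOH, toluene, 60 °C) would give 13, and TsOH·H2O in THF/H2O as in step 7 would give 14.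

Step 1. The catalyst may discriminate poorly between the two enantiotopic migrating methylene groups, or induce the wrong sense. The fallback sets out from 1 and returns at 2, and breaks the mirror plane by enantioselective deprotonation instead. The suitable enantiomer of lithium bis(1-phenylethyl)amide with Me3SiCl (THF, −78 °C) would give [(4S)-4-butylcyclohex-1-en-1-yl]oxy(trimethyl)silane F9. Ozonolysis with NaBH4 work-up would give (4S)-4-(2-hydroxyethyl)octanoic acid F10. Yamaguchi lactonisation (2,4,6-trichlorobenzoyl chloride, Et3N; then DMAP, toluene, high dilution) would give 2.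

Further compounds
F1 | step 6 | (3S)-3-butyl-6,6-dimethoxyhexanal | CCCC[C@@H](CCC(OC)OC)CC=O
F2 | step 6 | (6Z,9S)-9-butyl-12,12-dimethoxydodec-6-enoic acid | CCCC[C@@H](CCC(OC)OC)C/C=C\CCCCC(=O)O
F3 | step 6 | (9R)-9-butyl-12,12-dimethoxydodecanoic acid | CCCC[C@@H](CCC(OC)OC)CCCCCCCC(=O)O
F4 | step 6 | (9R)-9-butyl-N,12,12-trimethoxy-N-methyldodecanamide | CCCC[C@@H](CCC(OC)OC)CCCCCCCC(=O)N(C)OC
F5 | step 6 | (13R)-13-butyl-16,16-dimethoxy-1-(trimethylsilyl)hexadec-1-yn-5-one | CCCC[C@@H](CCC(OC)OC)CCCCCCCC(=O)CCC#C[Si](C)(C)C
F6 | step 7 | methyl (14R)-14-butyl-17,17-dimethoxy-6-oxoheptadec-2-ynoate | CCCC[C@@H](CCC(OC)OC)CCCCCCCC(=O)CCC#CC(=O)OC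
F7 | step 7 | methyl (2E,14R)-14-butyl-17,17-dimethoxy-6-oxo-3-(pyrrolidin-1-yl)heptadec-2-enoate | CCCC[C@@H](CCC(OC)OC)CCCCCCCC(=O)CC/C(=C\C(=O)OC)N1CCCC1
F8 | step 7 | methyl (14R)-14-butyl-17,17-dimethoxy-3,6-dioxoheptadecanoate | CCCC[C@@H](CCC(OC)OC)CCCCCCCC(=O)CCC(=O)CC(=O)OC
F9 | step 1 | [(4S)-4-butylcyclohex-1-en-1-yl]oxy(trimethyl)silane | CCCC[C@H]1CCC(O[Si](C)(C)C)=CC1
F10 | step 1 | (4S)-4-(2-hydroxyethyl)octanoic acid | CCCC[C@@H](CCC(=O)O)CCO
A1 | direct plan | 2-(5-bromopentyl)furan | BrCCCCCc1ccco1
A2 | direct plan | methyl 2-[5-(5-bromopentyl)furan-2-yl]acetate | COC(=O)Cc1ccc(CCCCCBr)o1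
A3 | direct plan | (4S)-4-ethenyl-1,1-diethoxyoctane | CCCC[C@@H](CCC(OCC)OCC)C=C
A4 | direct plan | (Z)-1-chlorohept-2-ene | CCCC/C=C\CCl
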